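Rivularin A is disconnected at C3' of the primed (2',4',5'-tribromo) indole, the one carbon that joins N1 of the unprimed 2,3,5-tribromoindole to C3a' and C2'. An isocyanide carbon carries exactly this substitution after it has inserted into an aryl–palladium bond and been trapped by an enolate. A single imidoylative cyclisation therefore makes C3a'–C3' and C2'–C3', closes the primed pyrrole ring and brings in N1–C3' ready-made. Its precursors are tert-butyl N-Boc-N-(3,4-dibromo-2-iodophenyl)glycinate and 4-bromo-2-(2,2-dimethoxyethyl)phenyl isocyanide. The acetal arm later closes the unprimed pyrrole ring, and the all-tert-butyl protection falls in one acid step.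

Key step: step 9

Remark: the target is drawn without a descriptor for the hindered N1–C3' axis, so no control of axial configuration is attempted and the compound is made as drawn.

Step 1
Reactants: 1 3-bromo-2-iodoaniline
Product: 2 3,4-dibromo-2-iodoaniline
Conditions: NBS (1.0 equiv), DMF, 0 °C
Reagents that add atoms: N-bromosuccinimide, O=C1CCC(=O)N1Br
Why: Electrophilic aromatic bromination (SEAr) with NBS in DMF is para-selective for free anilines, so the bromine should enter at C4 next to the existing bromine and not at the ortho position C6.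

Step 2
Reactants: 2 3,4-dibromo-2-iodoaniline
Product: 3 tert-butyl (3,4-dibromo-2-iodophenyl)carbamate
Conditions: NaN(SiMe3)2 (2.1 equiv), Boc2O (1.1 equiv), THF, 0 °C → rt; aq. NH4Cl quench
Reagents that add atoms: di-tert-butyl dicarbonate, CC(C)(C)OC(=O)OC(=O)OC(C)(C)C
Why: N-acylation of the sodium anilide, formed from the hindered and electron-poor aniline with two equivalents of NaN(SiMe3)2, by Boc2O should stop at the mono-carbamate because the product stays as its unreactive sodium salt until the quench.

Step 3
Reactants: 3 tert-butyl (3,4-dibromo-2-iodophenyl)carbamate; 4 tert-butyl bromoacetate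
Product: 5 tert-butyl N-(tert-butoxycarbonyl)-N-(3,4-dibromo-2-iodophenyl)glycinate
Conditions: NaH (1.2 equiv), DMF, 0 °C → rt
Reagents that add atoms: none
Why: SN2 N-alkylation of the sodium salt of the aryl carbamate by the reactive α-bromo ester is standard and leaves the aryl halides untouched.

Step 4
Reactants: 6 4-bromo-2-methyl-1-nitrobenzene; 7 N,N-dimethylformamide dimethyl acetal
Product: 8 (E)-2-(5-bromo-2-nitrophenyl)-N,N-dimethylethen-1-amine
Conditions: 7 (3 equiv), DMF, 110 °C
Reagents that add atoms: none
Why: Leimgruber–Batcho enamine formation: the ortho-nitro group acidifies the methyl group enough for condensation with the formamide acetal, and the push–pull enamine forms as the E isomer.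

Step 5
Reactants: 8 (E)-2-(5-bromo-2-nitrophenyl)-N,N-dimethylethen-1-amine
Product: 9 4-bromo-2-(2,2-dimethoxyethyl)-1-nitrobenzene
Conditions: HCl (3 M in MeOH, 2 equiv), MeOH, 65 °C; aq. NaHCO3 work-up
Reagents that add atoms: methanol, CO
Why: Acid-mediated conversion of the β-nitroaryl enamine into the dimethyl acetal: C-protonation gives an iminium ion, methanol adds twice and dimethylamine leaves as its hydrochloride (transacetalisation).

Step 6
Reactants: 9 4-bromo-2-(2,2-dimethoxyethyl)-1-nitrobenzene
Product: 10 4-bromo-2-(2,2-dimethoxyethyl)aniline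
Conditions: H2 (1 atm), 5% Pt/C (sulfided), EtOAc, rt
Reagents that add atoms: none
Why: Catalytic hydrogenation of the nitro group over sulfided platinum is chemoselective in the presence of aryl bromides and runs at neutral pH, so neither hydrodebromination nor acid-induced cyclisation of the amino acetal is expected.

Step 7
Reactants: 10 4-bromo-2-(2,2-dimethoxyethyl)aniline
Product: 11 N-[4-bromo-2-(2,2-dimethoxyethyl)phenyl]formamide
Conditions: HCO2H/Ac2O (premixed, 55 °C, 2 h), then 10, THF, 0 °C
Reagents that add atoms: acetic formic anhydride, CC(=O)OC=O (made in the flask from formic acid, OC=O, and acetic anhydride, CC(=O)OC(C)=O)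
Why: N-formylation with the mixed anhydride occurs at the more electrophilic formyl carbonyl, and the low temperature and short contact with carboxylic acid should keep the acetal intact.

Step 8
Reactants: 11 N-[4-bromo-2-(2,2-dimethoxyethyl)phenyl]formamide
Product: 12 4-bromo-2-(2,2-dimethoxyethyl)phenyl isocyanide
Conditions: POCl3 (1.2 equiv), Et3N (5 equiv), CH2Cl2, −20 → 0 °C; aq. Na2CO3 work-up
Reagents that add atoms: none
Why: Dehydration of the N-aryl formamide with POCl3 and excess Et3N is the standard isocyanide synthesis, and the basic medium protects the acetal.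

Step 9
Reactants: 5 tert-butyl N-(tert-butoxycarbonyl)-N-(3,4-dibromo-2-iodophenyl)glycinate; 12 4-bromo-2-(2,2-dimethoxyethyl)phenyl isocyanide
Product: 14 di-tert-butyl 4,5-dibromo-3-{[4-bromo-2-(2,2-dimethoxyethyl)phenyl]amino}-1H-indole-1,2-dicarboxylate, via indolin-3-imine tautomer 13 (not isolated)
Conditions: Pd(OAc)2 (5 mol%), PPh3 (20 mol%), Cs2CO3 (2.5 equiv), DMF, 80 °C; 12 (1.3 equiv) added over 4 h by syringe pump
Reagents that add atoms: none
Why: Proposed new method: zerovalent palladium, generated from Pd(OAc)2 and PPh3, inserts into the C–I bond of 5, 1,1-insertion of isocyanide 12 then forms C3a'–C3' and leaves an imidoyl complex of divalent palladium that already contains the N1–C3' bond, carbonate-assisted metalation of the glycinate CH2 gives a six-membered C,C-palladacycle, and reductive elimination forms C2'–C3' to give imine 13, whose tautomerisation to the aromatic 3-aminoindole 14 makes the sequence irreversible. The closest known reaction type is the palladium-catalysed imidoylative coupling of aryl halides with isocyanides in which a tethered heteroatom or C–H nucleophile captures the imidoyl palladium, combined with intramolecular palladium-catalysed α-arylation of amino ester enolates. The primed pyrrole ring closes by C–C reductive elimination from the palladacycle, which corresponds formally to a 5-exo-trig attack of the enolate carbon on the imidoyl C=N carbon. No stereocentre remains, because C2' of 13 becomes sp2 on tautomerisation. The step needs oxidative addition at C–I only and one isocyanide insertion only: the first rests on the weaker C–I bond together with PPh3 and 80 °C, under which the three C–Br bonds should stay intact, the second on syringe-pump addition of 12 and on the two ortho substituents of the aryl–palladium species, while direct enolate arylation without insertion would need a four-membered ring and the benzylic CH2 of the acetal arm is far less acidic than the glycinate CH2.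

Step 10
Reactants: 14 di-tert-butyl 4,5-dibromo-3-{[4-bromo-2-(2,2-dimethoxyethyl)phenyl]amino}-1H-indole-1,2-dicarboxylate
Product: 16 4,5-dibromo-3-(5-bromo-1H-indol-1-yl)-1H-indole-2-carboxylic acid, via ring-closed N-Boc tert-butyl ester 15 (not isolated)
Conditions: TFA/CH2Cl2 (1:4), 0 °C → rt
Reagents that add atoms: none
Why: Acetal-to-indole cyclisation followed by acidolysis: TFA ionises the acetal to an oxocarbenium ion that the neighbouring diarylamine nitrogen traps (N1–C2, five-membered), loss of methanol aromatises the unprimed indole 15, and the N-Boc group and tert-butyl ester then fall as 2-methylpropene and CO2 to leave the NH indole acid.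

Step 11
Reactants: 16 4,5-dibromo-3-(5-bromo-1H-indol-1-yl)-1H-indole-2-carboxylic acid
Product: 19 rivularin A (2,4,5-tribromo-3-(2,3,5-tribromo-1H-indol-1-yl)-1H-indole), via C3-bromo acid 17 (not isolated), via decarboxylated pentabromide 18 (not isolated)
Conditions: NBS (3.1 equiv), LiOAc (20 mol%), dry DMF, 0 °C → rt, dark
Reagents that add atoms: N-bromosuccinimide, O=C1CCC(=O)N1Br
Why: Electrophilic bromination should take C3 of the N-aryl indole first (17), ipso attack at C2' of the indole-2-carboxylate with loss of CO2 (bromodecarboxylation of an electron-rich heteroaromatic acid) should follow (18), and the last equivalent should brominate C2 of the 3-bromoindole, the benzenoid positions being deactivated by their bromine substituents.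

Compound list
1 | 3-bromo-2-iodoaniline | Nc1cccc(Br)c1I | starting material
2 | 3,4-dibromo-2-iodoaniline | Nc1ccc(Br)c(Br)c1I | intermediate
3 | tert-butyl (3,4-dibromo-2-iodophenyl)carbamate | CC(C)(C)OC(=O)Nc1ccc(Br)c(Br)c1I | intermediate
4 | tert-butyl bromoacetate | CC(C)(C)OC(=O)CBr | starting material
5 | tert-butyl N-(tert-butoxycarbonyl)-N-(3,4-dibromo-2-iodophenyl)glycinate | CC(C)(C)OC(=O)CN(C(=O)OC(C)(C)C)c1ccc(Br)c(Br)c1I | intermediate
6 | 4-bromo-2-methyl-1-nitrobenzene | Cc1cc(Br)ccc1[N+](=O)[O-] | starting material
7 | N,N-dimethylformamide dimethyl acetal | COC(OC)N(C)C | starting material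
8 | (E)-2-(5-bromo-2-nitrophenyl)-N,N-dimethylethen-1-amine | CN(C)/C=C/c1cc(Br)ccc1[N+](=O)[O-] | intermediate
9 | 4-bromo-2-(2,2-dimethoxyethyl)-1-nitrobenzene | COC(OC)Cc1cc(Br)ccc1[N+](=O)[O-] | intermediate
10 | 4-bromo-2-(2,2-dimethoxyethyl)aniline | COC(OC)Cc1cc(Br)ccc1N | intermediate
11 | N-[4-bromo-2-(2,2-dimethoxyethyl)phenyl]formamide | COC(OC)Cc1cc(Br)ccc1NC=O | intermediate
12 | 4-bromo-2-(2,2-dimethoxyethyl)phenyl isocyanide | [C-]#[N+]c1ccc(Br)cc1CC(OC)OC | intermediate
13 | di-tert-butyl 4,5-dibromo-3-{[4-bromo-2-(2,2-dimethoxyethyl)phenyl]imino}indoline-1,2-dicarboxylate (racemic at C2, imine geometry not defined; not isolated) | CC(C)(C)OC(=O)C1N(C(=O)OC(C)(C)C)c2ccc(Br)c(Br)c2C1=Nc1ccc(Br)cc1CC(OC)OC | intermediate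
14 | di-tert-butyl 4,5-dibromo-3-{[4-bromo-2-(2,2-dimethoxyethyl)phenyl]amino}-1H-indole-1,2-dicarboxylate | CC(C)(C)OC(=O)c1n(C(=O)OC(C)(C)C)c2ccc(Br)c(Br)c2c1Nc1ccc(Br)cc1CC(OC)OC | intermediate
15 | di-tert-butyl 4,5-dibromo-3-(5-bromo-1H-indol-1-yl)-1H-indole-1,2-dicarboxylate (not isolated) | CC(C)(C)OC(=O)c1n(C(=O)OC(C)(C)C)c2ccc(Br)c(Br)c2c1-n1ccc2cc(Br)ccc21 | intermediate
16 | 4,5-dibromo-3-(5-bromo-1H-indol-1-yl)-1H-indole-2-carboxylic acid | OC(=O)c1[nH]c2ccc(Br)c(Br)c2c1-n1ccc2cc(Br)ccc21 | intermediate
17 | 4,5-dibromo-3-(3,5-dibromo-1H-indol-1-yl)-1H-indole-2-carboxylic acid (not isolated) | OC(=O)c1[nH]c2ccc(Br)c(Br)c2c1-n1cc(Br)c2cc(Br)ccc21 | intermediate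
18 | 2,4,5-tribromo-3-(3,5-dibromo-1H-indol-1-yl)-1H-indole (not isolated) | Brc1[nH]c2ccc(Br)c(Br)c2c1-n1cc(Br)c2cc(Br)ccc21 | intermediate
19 | rivularin A, 2,4,5-tribromo-3-(2,3,5-tribromo-1H-indol-1-yl)-1H-indole | Brc1ccc2c(c1)c(Br)c(Br)n2-c1c(Br)[nH]c2ccc(Br)c(Br)c12 | target

Total step count: 11
Longest linear sequence: 8 steps (steps 4 to 11, from 6 to 19)

Steps most likely to fail

Step 9. The imidoyl palladium species may take up further isocyanide or be sequestered by it before the weakly acidic glycinate carbon is metalated. Late in the reaction, oxidative addition into a C–Br bond could also start C–N coupling between product molecules. The fallback forms N1–C3' by carbonyl condensation instead; it sets out from 5 (and uses 10) and comes back to the route at 19. Iodine–magnesium exchange on 5 with iPrMgCl·LiCl (THF, −40 °C, then 0 °C) and attack of the arylmagnesium on the tert-butyl ester (Parham-type cyclisation) should give tert-butyl 4,5-dibromo-3-oxoindoline-1-carboxylate F1. Condensation of this ketone with aniline 10 under Ti(OiPr)4 (toluene, 60 °C, neutral so that the acetal is kept) should give, as its aromatic enamine tautomer, tert-butyl 4,5-dibromo-3-{[4-bromo-2-(2,2-dimethoxyethyl)phenyl]amino}-1H-indole-1-carboxylate F2. TFA/CH2Cl2 then removes the Boc group and closes the unprimed pyrrole ring to 4,5-dibromo-3-(5-bromo-1H-indol-1-yl)-1H-indole F3. NBS (3 equiv, DMF) brominates C2', C3 and C2 to give 19.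

Step 11. Three brominations in one flask may not stop at the intended sites, the 3-bromoindole may be oxidised before C2 is substituted, or the ipso substitution at C2' may lag behind. The fallback brominates site by site under protecting-group control; it sets out from 14 and comes back at 19. Pyridinium p-toluenesulfonate (toluene, 80 °C) closes only the unprimed pyrrole ring, so that 15 is isolated with both tert-butyl groups in place. NBS (2 equiv, THF) then brominates C3 and C2 of the unprimed indole alone, because the primed indole is blocked and deactivated by N-Boc and the C2' ester, to give di-tert-butyl 4,5-dibromo-3-(2,3,5-tribromo-1H-indol-1-yl)-1H-indole-1,2-dicarboxylate F4. TFA/CH2Cl2 at 0 °C gives 4,5-dibromo-3-(2,3,5-tribromo-1H-indol-1-yl)-1H-indole-2-carboxylic acid F5. One equivalent of NBS with catalytic LiOAc then effects a single bromodecarboxylation to 19.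

Step 10. tert-Butyl cations are released beside a freshly formed C3-unsubstituted indole and may alkylate it, the protonated indole may dimerise, or the acid may lose CO2 early. The fallback separates ring closure from deprotection and avoids protic acid in the second stage; it sets out from 14 and comes back at 16. Pyridinium p-toluenesulfonate (toluene, 80 °C) gives isolated 15. TMSOTf/2,6-lutidine (CH2Cl2, 0 °C → rt) then cleaves the N-Boc group and the tert-butyl ester through their silyl carbamate and silyl ester, with 2-methylpropene removed by the base, and methanolic work-up gives 16.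

Further compounds
F1 | step 9 | tert-butyl 4,5-dibromo-3-oxoindoline-1-carboxylate | CC(C)(C)OC(=O)N1CC(=O)c2c(Br)c(Br)ccc21
F2 | step 9 | tert-butyl 4,5-dibromo-3-{[4-bromo-2-(2,2-dimethoxyethyl)phenyl]amino}-1H-indole-1-carboxylate | CC(C)(C)OC(=O)n1cc(Nc2ccc(Br)cc2CC(OC)OC)c2c(Br)c(Br)ccc21
F3 | step 9 | 4,5-dibromo-3-(5-bromo-1H-indol-1-yl)-1H-indole | Brc1ccc2[nH]cc(-n3ccc4cc(Br)ccc43)c2c1Br
F4 | step 11 | di-tert-butyl 4,5-dibromo-3-(2,3,5-tribromo-1H-indol-1-yl)-1H-indole-1,2-dicarboxylate | CC(C)(C)OC(=O)c1n(C(=O)OC(C)(C)C)c2ccc(Br)c(Br)c2c1-n1c(Br)c(Br)c2cc(Br)ccc21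
F5 | step 11 | 4,5-dibromo-3-(2,3,5-tribromo-1H-indol-1-yl)-1H-indole-2-carboxylic acid | OC(=O)c1[nH]c2ccc(Br)c(Br)c2c1-n1c(Br)c(Br)c2cc(Br)ccc21
F0 | step 10 | none | none
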